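**Plan**

1. Locants: ring carbons C1–C12 as they occur in the target SMILES (C1 carries the chain; ring A = C1–C6, ring B = C4-C5-C7-C12, ring C = C7-C8-C11-C12, ring D = C8-C9-C10-C11); chain C1' (on C1) to C8' (on oxygen); R = 8-[(2,2-dimethyl-1,3-dioxan-5-yl)oxy]octyl.
2. Enabling feature: ring D ends in the unsubstituted C9–C10 edge (two CH2 groups on C8 and C11), so C9 and C10 can first be tied through sulfur in an unstrained thiolane dioxide and bonded to each other only at the end.
3. Retrosynthetic cuts, in order: C9–C10 (SO2 extrusion); C9–S and C10–S; C7–C8 and C11–C12 (ring C); C3–C4 and C5–C6 (ring A, built onto a ready-made ring B); C1–C1'; O–C8'.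
4. Forward: ether chain and diene; Diels–Alder on cyclobutenone gives rings A and B; hydrogenation and Shapiro olefination; photoaddition of maleic anhydride gives ring C; diol, dimesylate, thiolane, sulfone; Ramberg–Bäcklund contraction gives ring D; diimide reduction and acetonide hydrolysis.
5. Stereochemistry: C4 and C5 from the chiral boron Lewis acid in the Diels–Alder step; C1 from hydrogenation on the convex face; C7, C8, C11 and C12 from exo, anti photoaddition; no stereocentre is made after step 9.

Key step: step 14

Assumption: the facial model accepted for 2-cycloalkenones bound to cationic oxazaborolidines (boron on the carbonyl lone pair syn to C-α, α-C–H···O contact, diene entering opposite the shielding phenyl) is taken to hold for cyclobutenone and points to the catalyst built from (R)-diphenylprolinol; should the adduct prove antipodal, the (S)-derived catalyst is used and nothing else changes.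

**Route**

Step 1
Reactants: 1 2,2-dimethyl-1,3-dioxan-5-ol; 2 1,8-dibromooctane
Product: 4 5-[(8-bromooctyl)oxy]-2,2-dimethyl-1,3-dioxane, via sodium dioxanolate 3 (not isolated)
Conditions: NaH, THF, 0 °C; then 2 (excess), DMF, 0 °C to rt
Reagents that add atoms: none
Why: Williamson ether synthesis, in which the sodium alkoxide displaces one primary bromide by SN2 and the excess of dibromide keeps double alkylation down.

Step 2
Reactants: 4 5-[(8-bromooctyl)oxy]-2,2-dimethyl-1,3-dioxane; 5 2-chlorobuta-1,3-diene (chloroprene)
Product: 7 2-{8-[(2,2-dimethyl-1,3-dioxan-5-yl)oxy]octyl}buta-1,3-diene, via alkylmagnesium bromide 6 (not isolated)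
Conditions: Mg, THF, rt to 40 °C; then 5, NiCl2(dppp) (cat., dppp = 1,3-bis(diphenylphosphino)propane), THF, 0 °C to rt
Reagents that add atoms: none
Why: Kumada coupling of the primary Grignard reagent with the vinylic C–Cl bond of chloroprene, the standard entry to 2-alkylbuta-1,3-dienes, forms C1–C1' and leaves the acetal and ether untouched.

Step 3
Reactants: 8 3-oxocyclobutane-1-carboxylic acid
Product: 9 3-bromocyclobutan-1-one
Conditions: HgO, Br2, MgSO4, CH2Cl2, reflux
Reagents that add atoms: bromine, BrBr
Why: Hunsdiecker bromodecarboxylation in its HgO/Br2 form, in which the acyl hypobromite loses CO2 and the cyclobutyl radical takes up bromine while the ketone is inert.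

Step 4
Reactants: 9 3-bromocyclobutan-1-one
Product: 10 cyclobut-2-en-1-one
Conditions: n-Bu3N, neat, rt; vacuum transfer into a −78 °C trap, kept as a cold CH2Cl2 solution
Reagents that add atoms: none
Why: E1cB loss of HBr from the β-bromo ketone with a tertiary amine gives the volatile strained enone, which is distilled away from the ammonium salt before it can oligomerise.

Step 5
Reactants: 10 cyclobut-2-en-1-one; 7 2-{8-[(2,2-dimethyl-1,3-dioxan-5-yl)oxy]octyl}buta-1,3-diene
Product: 11 (1R,6R)-3-R-bicyclo[4.2.0]oct-3-en-7-one (cis-fused rings A and B; alkene C1=C2 and ketone C12 in the locants of the plan)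
Conditions: B-(o-tolyl)oxazaborolidine from (R)-α,α-diphenylprolinol (cat.), AlBr3 (cat., slightly less than the oxazaborolidine), CH2Cl2, −78 °C; Et3N quench
Reagents that add atoms: none
Why: Enantioselective Diels–Alder reaction under chiral oxazaborolidinium Lewis acid catalysis, in which the boron-bound enone takes up the diene on the face not covered by the catalyst phenyl group (this fixes C4 and C5, cis by suprafacial addition) and the 2-alkyl group directs para regiochemistry, so that the chain ends on C1.

Step 6
Reactants: 11 (1R,6R)-3-R-bicyclo[4.2.0]oct-3-en-7-one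
Product: 12 (1R,3S,6R)-3-R-bicyclo[4.2.0]octan-7-one (H1, H4 and H5 on one face; chain cis to ring B)
Conditions: H2 (1 atm), Pd/C, EtOAc, rt
Reagents that add atoms: none
Why: Heterogeneous catalytic hydrogenation, in which the trisubstituted alkene should bind to the metal through the convex face of the cis-fused bicycle (the face of H4 and H5, away from ring B), so that the new hydrogen on C1 is cis to H4 and H5; ketone and acetal are not reduced.

Step 7
Reactants: 12 (1R,3S,6R)-3-R-bicyclo[4.2.0]octan-7-one
Product: 13 p-toluenesulfonylhydrazone of 12 (C12=N–NHTs)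
Conditions: TsNHNH2, MeOH, rt
Reagents that add atoms: p-toluenesulfonyl hydrazide, Cc1ccc(cc1)S(=O)(=O)NN
Why: Condensation of the strained, reactive cyclobutanone with the sulfonyl hydrazide needs no acid catalyst, which spares the acetonide.

Step 8
Reactants: 13 p-toluenesulfonylhydrazone of 12
Product: 16 3-R-bicyclo[4.2.0]oct-7-ene (cyclobutene C7=C12; C1 C4 C5 unchanged), via dilithiated tosylhydrazone 14 (not isolated), via C12 vinyllithium 15 (not isolated)
Conditions: n-BuLi (2.5 equiv), TMEDA, THF, −78 °C to rt; then H2O
Reagents that add atoms: none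
Why: Shapiro reaction, in which deprotonation at N–H and then at the C7 methylene (the less substituted α-carbon, syn to the sulfonamide nitrogen), loss of sulfinate and N2 and protonation of the vinyllithium place the double bond at C7=C12 and not at the bridgehead.

Step 9
Reactants: 16 3-R-bicyclo[4.2.0]oct-7-ene; 17 maleic anhydride
Product: 18 tetracyclic anhydride (rings A, B, C and a five-membered anhydride C8–C9(=O)–O–C10(=O)–C11; cis-anti-cis-anti-cis)
Conditions: hν (Hg lamp, Pyrex, >300 nm), PhCOMe (sensitiser), 17 (excess), acetone, 10 °C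
Reagents that add atoms: none
Why: Triplet-sensitised [2+2] photocycloaddition of maleic anhydride to the strained cyclobutene forms C7–C8 and C11–C12 on the convex face of the bicyclo[4.2.0]octene (anti to ring A), with the anhydride ring settling anti to ring B in the biradical closure, which sets C7, C8, C11 and C12.

Step 10
Reactants: 18 tetracyclic anhydride
Product: 19 diol (CH2OH on C8 and on C11, cis on ring C)
Conditions: LiAlH4, THF, 0 °C to reflux; aqueous NaOH work-up
Reagents that add atoms: none
Why: Hydride reduction of the cyclic anhydride to the cis 1,4-diol, which touches no stereocentre and leaves the acetal intact.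

Step 11
Reactants: 19 diol
Product: 20 bis(methanesulfonate) of 19
Conditions: MsCl, Et3N, CH2Cl2, 0 °C
Reagents that add atoms: methanesulfonyl chloride, CS(=O)(=O)Cl
Why: Sulfonylation of both primary alcohols under amine base turns them into leaving groups without acid.

Step 12
Reactants: 20 bis(methanesulfonate)
Product: 21 tetracyclic sulfide (thiolane, sulfur between C9 and C10, cis-fused to ring C)
Conditions: Na2S·9H2O, DMF, 80 °C
Reagents that add atoms: sodium sulfide, [Na+].[Na+].[S-2]
Why: Double SN2 displacement by sulfide, the second a 5-exo-tet closure, is the established way from cis-1,2-bis(sulfonyloxymethyl)cyclobutanes to 3-thiabicyclo[3.2.0]heptanes.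

Step 13
Reactants: 21 tetracyclic sulfide
Product: 23 tetracyclic sulfone (thiolane 1,1-dioxide; SO2 between C9/C10), via sulfoxide 22 (not isolated)
Conditions: mCPBA (2.2 equiv), NaHCO3, CH2Cl2, 0 °C to rt
Reagents that add atoms: 3-chloroperoxybenzoic acid, OOC(=O)c1cccc(Cl)c1
Why: Peracid oxidation of the sulfide through the sulfoxide to the sulfone, with bicarbonate buffering to protect the acetonide; nothing else in the molecule is oxidisable.

Step 14
Reactants: 23 tetracyclic sulfone
Product: 26 acetonide-protected lipid containing cyclobutene ring D (C9=C10), via C9 bromo sulfone 24 (not isolated), via episulfone 25 (not isolated)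
Conditions: CBr2F2, KOH/Al2O3, t-BuOH/CH2Cl2, 0 °C to rt
Reagents that add atoms: none
Why: KOH on alumina deprotonates C9 (or C10), the carbanion takes bromine from CBr2F2 to give 24, a second deprotonation at the other α-carbon displaces bromide to give episulfone 25, and cheletropic loss of SO2 leaves the C9=C10 bond. The closest known reaction is the one-flask halogenative Ramberg–Bäcklund rearrangement of dialkyl and cyclic sulfones, including the contraction of 3-thiabicyclo[3.2.0]heptane 3,3-dioxides to bicyclo[2.2.0]hex-2-enes. Ring D is closed by a 3-exo-tet C9–C10 bond formation inside the five-membered ring followed by SO2 extrusion, a five-to-four ring contraction paid for by irreversible loss of a gas. No stereocentre is created, and C8 and C11, which are not acidic, keep the configuration set in step 9. The step needs only monohalogenation at a sulfone α-carbon; C9 and C10 are the only acidic CH2 groups and either one leads to the same alkene, while the ether, the acetal and the cyclobutane σ bonds are inert to the base.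

Step 15
Reactants: 26 acetonide-protected lipid with cyclobutene ring D
Product: 27 acetonide-protected saturated lipid (ring D as cyclobutane)
Conditions: 2-nitrobenzenesulfonyl hydrazide, Et3N, CH2Cl2, rt
Reagents that add atoms: none
Why: Diimide reduction, in which diimide released from the sulfonyl hydrazide transfers two hydrogens concertedly to the strained C9=C10 bond without the metal-mediated cleavage of cyclobutane σ bonds that catalytic hydrogenation could cause; no stereocentre results.

Step 16
Reactants: 27 acetonide-protected saturated lipid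
Product: 28 target, 2-({8-[ladderane ring C1]octyl}oxy)propane-1,3-diol (CNP0193334.1)
Conditions: AcOH/H2O (4:1), THF, rt
Reagents that add atoms: none
Why: Acid-catalysed acetal hydrolysis frees the two primary alcohols, and the saturated ladder and the dialkyl ether are stable to dilute acetic acid.

**Compound list**

1 | 2,2-dimethyl-1,3-dioxan-5-ol | CC1(C)OCC(O)CO1 | starting material
2 | 1,8-dibromooctane | BrCCCCCCCCBr | starting material
3 | sodium 2,2-dimethyl-1,3-dioxan-5-olate | CC1(C)OCC([O-])CO1.[Na+] | intermediate (not isolated)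
4 | 5-[(8-bromooctyl)oxy]-2,2-dimethyl-1,3-dioxane | CC1(C)OCC(CO1)OCCCCCCCCBr | intermediate
5 | 2-chlorobuta-1,3-diene (chloroprene, stabilised solution) | C=CC(Cl)=C | starting material
6 | {8-[(2,2-dimethyl-1,3-dioxan-5-yl)oxy]octyl}magnesium bromide | CC1(C)OCC(CO1)OCCCCCCCC[Mg]Br | intermediate (not isolated)
7 | 2-{8-[(2,2-dimethyl-1,3-dioxan-5-yl)oxy]octyl}buta-1,3-diene | CC1(C)OCC(CO1)OCCCCCCCCC(=C)C=C | intermediate
8 | 3-oxocyclobutane-1-carboxylic acid | O=C1CC(C1)C(=O)O | starting material
9 | 3-bromocyclobutan-1-one | O=C1CC(Br)C1 | intermediate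
10 | cyclobut-2-en-1-one | O=C1CC=C1 | intermediate
11 | (1R,6R)-3-R-bicyclo[4.2.0]oct-3-en-7-one, cis-fused Diels–Alder adduct | CC1(C)OCC(CO1)OCCCCCCCCC1=CC[C@@H]2[C@H](C1)CC2=O | intermediate
12 | (1R,3S,6R)-3-R-bicyclo[4.2.0]octan-7-one, H1/H4/H5 cis | CC1(C)OCC(CO1)OCCCCCCCC[C@H]1CC[C@@H]2[C@H](C1)CC2=O | intermediate
13 | p-toluenesulfonylhydrazone of 12 | CC1(C)OCC(CO1)OCCCCCCCC[C@H]1CC[C@@H]2[C@H](C1)CC2=NNS(=O)(=O)c1ccc(C)cc1 | intermediate
14 | N,C7-dilithiated tosylhydrazone | CC1(C)OCC(CO1)OCCCCCCCC[C@H]1CC[C@@H]2[C@H](C1)C([Li])C2=NN([Li])S(=O)(=O)c1ccc(C)cc1 | intermediate (not isolated)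
15 | C12 vinyllithium (C7=C12) | CC1(C)OCC(CO1)OCCCCCCCC[C@H]1CC[C@@H]2[C@H](C1)C=C2[Li] | intermediate (not isolated)
16 | 3-R-bicyclo[4.2.0]oct-7-ene, cyclobutene C7=C12, C1/C4/C5 as in 12 | CC1(C)OCC(CO1)OCCCCCCCC[C@H]1CC[C@@H]2[C@H](C1)C=C2 | intermediate
17 | maleic anhydride | O=C1C=CC(=O)O1 | starting material
18 | tetracyclic anhydride, rings A–C plus anhydride across C8/C11, cis-anti-cis-anti-cis | CC1(C)OCC(CO1)OCCCCCCCC[C@H]1CC[C@@H]2[C@H](C1)[C@H]1[C@@H]3C(=O)OC(=O)[C@@H]3[C@@H]21 | intermediate
19 | diol, cis CH2OH groups on C8 and C11 | CC1(C)OCC(CO1)OCCCCCCCC[C@H]1CC[C@@H]2[C@H](C1)[C@H]1[C@H](CO)[C@H](CO)[C@@H]21 | intermediate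
20 | bis(methanesulfonate) of 19 | CC1(C)OCC(CO1)OCCCCCCCC[C@H]1CC[C@@H]2[C@H](C1)[C@H]1[C@H](COS(C)(=O)=O)[C@H](COS(C)(=O)=O)[C@@H]21 | intermediate
21 | tetracyclic sulfide (thiolane, S between C9 and C10) | CC1(C)OCC(CO1)OCCCCCCCC[C@H]1CC[C@@H]2[C@H](C1)[C@H]1[C@@H]3CSC[C@@H]3[C@@H]21 | intermediate
22 | tetracyclic sulfoxide (either configuration at sulfur) | CC1(C)OCC(CO1)OCCCCCCCC[C@H]1CC[C@@H]2[C@H](C1)[C@H]1[C@@H]3CS(=O)C[C@@H]3[C@@H]21 | intermediate (not isolated)
23 | tetracyclic sulfone, 6-4-4-5 skeleton | CC1(C)OCC(CO1)OCCCCCCCC[C@H]1CC[C@@H]2[C@H](C1)[C@H]1[C@@H]3CS(=O)(=O)C[C@@H]3[C@@H]21 | intermediate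
24 | α-bromo sulfone, Br on C9 (the C10 regioisomer behaves alike; configuration at the CHBr carbon open) | CC1(C)OCC(CO1)OCCCCCCCC[C@H]1CC[C@@H]2[C@H](C1)[C@H]1[C@@H]3C(Br)S(=O)(=O)C[C@@H]3[C@@H]21 | intermediate (not isolated)
25 | episulfone (thiirane 1,1-dioxide on C9–C10; either face) | CC1(C)OCC(CO1)OCCCCCCCC[C@H]1CC[C@@H]2[C@H](C1)[C@H]1[C@@H]3C4C([C@@H]3[C@@H]21)S4(=O)=O | intermediate (not isolated)
26 | acetonide-protected lipid with cyclobutene ring D (C9=C10) | CC1(C)OCC(CO1)OCCCCCCCC[C@H]1CC[C@@H]2[C@H](C1)[C@H]1[C@@H]3C=C[C@@H]3[C@@H]21 | intermediate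
27 | acetonide-protected saturated lipid | CC1(C)OCC(CO1)OCCCCCCCC[C@H]1CC[C@@H]2[C@H](C1)[C@H]1[C@@H]3CC[C@@H]3[C@@H]21 | intermediate
28 | CNP0193334.1, 2-{[8-(ladderanyl)octyl]oxy}propane-1,3-diol | OCC(CO)OCCCCCCCC[C@H]1CC[C@@H]2[C@H](C1)[C@H]1[C@@H]3CC[C@@H]3[C@@H]21 | target

**Step count and risks**

Total: 16 steps. Longest linear sequence: 14 steps (steps 1, 2 and 5 to 16; the branch through steps 3 and 4 is equally long).

Steps most likely to fail:

1. Step 14. The three-membered closure inside the strained bicyclic sulfone may be slower than a second bromination, so over-halogenation could consume the sulfone; difluorocarbene could also add to the strained alkene. The fallback sets out from sulfide 21 and installs a single halogen before oxidation. N-Chlorosuccinimide in CH2Cl2 at rt should give, through the chlorosulfonium and thionium ions, the α-chloro sulfide F1. This is oxidised without purification by mCPBA (NaHCO3, CH2Cl2, 0 °C) to the α-chloro sulfone F2. KOtBu in THF (−78 °C to rt) then effects the base-only Ramberg–Bäcklund rearrangement, with no halogen donor or carbene source present, and the route is rejoined at 26.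

2. Step 5. The ether and acetal oxygens of the diene may bind the Lewis acid, which would cost turnover and facial control, and the strained enone may polymerise under the acid. The fallback sets out from 10 and 7 and uses no Lewis acid. Uncatalysed cycloaddition (toluene, rt to 45 °C) should give the racemic cis adduct F3, separated from the minor regioisomer. NaBH4 in MeOH at 0 °C, with hydride entering on the convex face, gives the racemic endo alcohol F4. Immobilised Candida antarctica lipase B with vinyl acetate in tert-butyl methyl ether is expected, by the usual empirical model for secondary carbinols, to leave the alcohol F5 of the required configuration ((S) at C12) and to convert its antipode into the acetate F6. After separation, F5 is oxidised with Dess–Martin periodinane and the route is rejoined at 11.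

3. Step 6. Hydrogen delivery may show low facial discrimination, since the bias comes only from the remote four-membered ring, and the double bond may migrate on palladium before reduction. The fallback sets out from 11 and adds a removable shield. LiBH(s-Bu)3 in THF at −78 °C gives the endo alcohol F7 (the same substance as F5). Triisopropylsilyl triflate and 2,6-lutidine give the silyl ether F8, whose bulky endo silyloxy group lies over the concave face of ring A. H2 over Pd/C should then give the saturated silyl ether F9 with the C1 hydrogen cis to H4 and H5. Tetrabutylammonium fluoride gives the saturated alcohol F10, and Dess–Martin periodinane oxidises it to rejoin the route at 12.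

**Further compounds**

F1 | step 14 | α-chloro sulfide, Cl on C9 (C10 regioisomer equivalent) | CC1(C)OCC(CO1)OCCCCCCCC[C@H]1CC[C@@H]2[C@H](C1)[C@H]1[C@@H]3C(Cl)SC[C@@H]3[C@@H]21
F2 | step 14 | α-chloro sulfone, Cl on C9 | CC1(C)OCC(CO1)OCCCCCCCC[C@H]1CC[C@@H]2[C@H](C1)[C@H]1[C@@H]3C(Cl)S(=O)(=O)C[C@@H]3[C@@H]21
F3 | step 5 | racemic cis adduct, both enantiomers written | CC1(C)OCC(CO1)OCCCCCCCCC1=CC[C@@H]2[C@H](C1)CC2=O.CC1(C)OCC(CO1)OCCCCCCCCC1=CC[C@H]2[C@@H](C1)CC2=O
F4 | step 5 | racemic endo alcohol, both enantiomers written | CC1(C)OCC(CO1)OCCCCCCCCC1=CC[C@@H]2[C@H](C1)C[C@@H]2O.CC1(C)OCC(CO1)OCCCCCCCCC1=CC[C@H]2[C@@H](C1)C[C@H]2O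
F5 | step 5 | endo alcohol of the required configuration, (1R,6R,7S)-3-R-bicyclo[4.2.0]oct-3-en-7-ol | CC1(C)OCC(CO1)OCCCCCCCCC1=CC[C@@H]2[C@H](C1)C[C@@H]2O
F6 | step 5 | acetate of the antipodal endo alcohol | CC1(C)OCC(CO1)OCCCCCCCCC1=CC[C@H]2[C@@H](C1)C[C@H]2OC(C)=O
F7 | step 6 | endo alcohol from 11 (identical with F5) | CC1(C)OCC(CO1)OCCCCCCCCC1=CC[C@@H]2[C@H](C1)C[C@@H]2O
F8 | step 6 | triisopropylsilyl ether of F7 | CC1(C)OCC(CO1)OCCCCCCCCC1=CC[C@@H]2[C@H](C1)C[C@@H]2O[Si](C(C)C)(C(C)C)C(C)C
F9 | step 6 | saturated triisopropylsilyl ether, H1/H4/H5 cis | CC1(C)OCC(CO1)OCCCCCCCC[C@H]1CC[C@@H]2[C@H](C1)C[C@@H]2O[Si](C(C)C)(C(C)C)C(C)C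
F10 | step 6 | saturated endo alcohol | CC1(C)OCC(CO1)OCCCCCCCC[C@H]1CC[C@@H]2[C@H](C1)C[C@@H]2O
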